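## The problem

Selaginellin (22) is achiral, so no stereocentre has to be set and none can steer another; the cyclohexadienone and the 4-hydroxyphenyl ring on the methide carbon are interchanged by a proton shift. The difficulty is regiochemical: ring A is a benzene with four different substituents on four neighbouring carbons, namely the methide carbon on C1, a 4-hydroxyphenyl ring on C2, a hydroxymethyl group on C5 and a (4-hydroxyphenyl)ethynyl group on C6, with hydrogen only on C3 and C4. The two bulkiest groups, on C1 and C6, are each flanked on both sides, so substitution of a preformed benzene offers no reliable way to place them. The outer aryl rings are joined to ring A only through single bonds, an alkyne and the methide carbon, so they can be bought and the real construction problem is ring A. Several groups are fragile: the para-quinone methide is an electrophile that forms from the 4-hydroxyphenyl carbinol by loss of water and must be unveiled last; the diarylalkyne lies between two oxygen nucleophiles (the C5 hydroxymethyl group and the carbinol on C1) that can add across it under strong base or electrophilic activation; the triaryl cation can close onto the C2 aryl ring to a 9,9-diarylfluorene in strong acid; and the benzylic hydroxyl is exchanged by Lewis-acidic halides. The enabling feature is the pattern on C1, C6 and C5, a carbon at the acid oxidation level, a position that can hold oxygen and an oxygenated one-carbon arm, which is the pattern of a 3-(oxymethyl)salicylate, while C2–C3–C4 with the aryl group on C2 is an aryl ketone three-carbon unit. Ring A can therefore be closed from the dienol ether of a β-keto ester and an aryl β-keto acetal.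

## Retrosynthesis

**Unmasking (22 from 20).** The last operation is chosen first because it fixes the protecting groups of the whole route. Quinone methide 22 is the dehydration product of pentahydroxy carbinol 21, which is traced to the fully silylated carbinol 20. Four O–Si bonds and the carbinol C–O bond are broken, no skeletal bond. Methyl ethers on the three phenols would need a boron trihalide at the end, which would turn the benzylic oxygen into a halide, activate the alkyne towards its oxygen neighbours and favour fluorene closure. Silyl ethers come off with buffered fluoride. Compound 20 is no simpler in skeleton than 22, but it is stable, non-polar and free of the quinone methide. The forward step must cleave one primary alkyl silyl ether and three aryl silyl ethers without exposing the alkyne to a free alkoxide or to strong acid.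

**The methide carbon (20 from 16 and 17).** The two C–C bonds from the future methide carbon to its two identical aryl rings are cut. This gives methyl ester 16 and two equivalents of aryllithium 18, made from two equivalents of bromide 17. Cutting the bond between ring A and this carbon instead would need a metalated ring A at a position flanked by an aryl and an alkynyl group. The ester cut uses the carbon that the annulation leaves on C1 anyway and exploits the identity of the two rings. The precursor loses two aryl rings and the quaternary centre. The forward reaction must drive a double addition through ketone 19 at a 2,6-disubstituted benzoate and stop before the tertiary alkoxide adds to the alkyne.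

**The alkyne (16 from 14 and 15; 14 from 13).** The C6–C(sp) bond is cut to aryl triflate 14 and terminal alkyne 15, and the triflate is traced to phenol 13. Cutting the other alkyne bond, C(sp)–aryl, would leave an ethynyl group on ring A that has no direct origin in the annulation. The oxygen on C6 is exactly what the salicylate synthesis provides. The cut removes the third purchased ring and leaves a trisubstituted salicylate. The coupling must occur at a triflate between an ester and a silyloxymethyl group. The ortho ester helps oxidative addition, and a linear alkyne is the least demanding partner for such a position.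

**Ring A (13 from 6 and 11).** The C4–C5 and C1–C2 bonds of ring A are cut. This divides salicylate 13 into 1,3-bis(silyloxy)diene 6 and β-keto acetal 11. Diene 6 supplies C1 with its ester carbon, C6 with its oxygen and C5 with its silyloxymethyl arm; acetal 11 supplies C2 with its aryl ring, C3 and C4. Against cross-coupling routes from a preformed benzene, this cut places all four ring A substituents in one step from open-chain partners. Against other pairings of ring bonds, it uses a component whose two ends differ greatly in electrophilicity, which decides the orientation. The precursors are a protected β-keto ester and a protected β-keto aldehyde. The forward reaction has to join the diene terminus to the acetal carbon before the ester-bearing carbon closes on the ketone. It must also leave one alkyl and one aryl silyl ether intact under a Lewis acid, which is why the aryl oxygen of 11 carries the robust triisopropylsilyl group.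

**Diene 6 (from 5, 4, 1 and 2).** Two O–Si bonds are cut back to silyl enol ether 5 and β-keto ester 4. The C–C bond between the γ-carbon and the oxymethyl carbon is then cut to methyl acetoacetate 1, through its dianion 3, and chloromethyl silyl ether 2. An aldol of 3 with formaldehyde would give a δ-hydroxy β-keto ester that dehydrates easily and needs a separate silylation. Alkylation with 2 delivers the protected arm in one step. The forward sequence must silylate the γ-position without expelling the β-silyloxy group, which argues for trapping the dienolate as it forms.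

**Keto acetal 11 (from 8 and 9; 8 from 7).** The C–C bond between the ketone α-carbon and the acetal carbon is cut to acetophenone 8 and trimethyl orthoformate 9, used as its carbenium salt 10. Acetophenone 8 comes from 4'-hydroxyacetophenone 7. A Claisen formylation with alkoxide followed by acidic acetalisation would endanger the aryl silyl ether. The carbenium route is non-nucleophilic and gives the acetal oxidation level directly. Both precursors are commodity chemicals.

## Roads not taken

Alternative 1: The cut is at the alkyne, which is traced to a diaryl ketone on C6: {6-[(tert-butyldimethylsilyloxy)methyl]-2-[methoxybis(4-methoxyphenyl)methyl]-3-(4-methoxyphenyl)phenyl}(4-methoxyphenyl)methanone A1. In the forward step lithio(trimethylsilyl)diazomethane A2 adds to the ketone. Peterson elimination and loss of nitrogen give an alkylidene carbene, and a 1,2-aryl shift (Colvin rearrangement) gives tert-butyl{[3-[methoxybis(4-methoxyphenyl)methyl]-4-(4-methoxyphenyl)-2-[(4-methoxyphenyl)ethynyl]phenyl]methoxy}dimethylsilane A3.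
- Merits: the alkyne is made from a carbonyl group, so no cross-coupling is needed at crowded C6. The triaryl carbon is already in place as a methyl ether, so no alkoxide ever sits next to the alkyne. Aryl migration in diaryl alkylidene carbenes is fast.
- Weak points: the step builds nothing of ring A. A1 already holds all four contiguous substituents, so the central problem is pushed back into an arene synthesis that the strategy does not solve. The carbonyl of A1 lies between a benzylic ether and a fully substituted triaryl carbon and is shielded, so addition of bulky A2 is uncertain. The carbene is within reach of the oxygen-activated benzylic C–H bonds (1,5-insertion) and of the methoxy oxygen. The methyl ethers commit the end game to boron trihalide chemistry.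
- Comparison: in the order of events at C1 and C6 this road is better. The chosen plan must add an aryllithium twice to ester 16 with the alkyne alongside and must couple the doubly flanked triflate 14. Against this it sets the ortho-ester activation of the triflate, a cold addition, and a key step that creates ring A itself in far fewer steps.

Alternative 2: The cut removes three ring A bonds (C1–C6, C2–C3, C4–C5) together with a lactone ring. The precursors are the ester-tethered diyne 1,1,3-tris(4-methoxyphenyl)prop-2-yn-1-yl 4-(tert-butyldimethylsilyloxy)but-2-ynoate A4 and acetylene A5. A [2+2+2] cycloaddition catalysed by RhCl(PPh3)3 A6 gives 3,3,4-tris(4-methoxyphenyl)-7-[(tert-butyldimethylsilyloxy)methyl]isobenzofuran-1(3H)-one A7.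
- Merits: three C–C bonds and two rings form in one step. The regiochemistry is fixed by the tether and by the symmetry of A5. The crowded triaryl carbon is made earlier on an open chain. In this respect, and in bonds formed per step, the alternative is better than the chosen plan, which must force a double addition onto hindered ester 16.
- Weak points: A4 is the ester of a tertiary, doubly 4-methoxybenzylic propargylic alcohol. It is hard to acylate and is prone to ionisation and to metal-induced acyloxy shift. The lactone carbonyl of A7 sits on C6, where the target needs an arylethynyl group. That carbon must be reduced, homologated by one carbon and arylated, which is at least three further steps beside a liberated tertiary alcohol. The phenols are again methyl ethers.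
- Comparison: the chosen plan sets against this a phenol on C6 that becomes the alkyne in two steps and an ester on C1 that becomes the carbinol in one.

Alternative 3: The cut is at C1–C6 and C2–C3. Methyl 6-[(4-methoxyphenyl)ethynyl]-2-oxo-2H-pyran-5-carboxylate A8 and 4,4',4''-(prop-1-yne-1,3,3-triyl)tris(methoxybenzene) A9 undergo inverse-demand Diels–Alder addition. Cycloreversion with loss of the lactone bridge gives methyl 3-[bis(4-methoxyphenyl)methyl]-4-(4-methoxyphenyl)-2-[(4-methoxyphenyl)ethynyl]benzoate A10.
- Merits: the step is thermal and metal-free. The alkyne is present from the start, so no coupling at a hindered triflate is needed. The C5 arm arrives as an ester that is reduced directly. In these respects the alternative is more direct.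
- Weak points: the regiochemistry rests on a weak bias. The two alkyne carbons of A9 differ little electronically, and the required orientation puts the bulky diarylmethyl group next to the alkynyl-bearing pyrone carbon, which sterics disfavour. An internal, hindered alkyne needs high temperature, at which the alkynyl group of A8 and the alkyne of A10 are competing dienophiles. The triarylmethane C–H of A10 must later be oxidised by hydride abstraction in the presence of an electron-rich alkyne. The phenols are again methyl ethers.
- Comparison: the chosen plan sets against this a regiochemistry decided by the large reactivity gap between an oxocarbenium ion and an aryl ketone, and a C1 carbon already at the ester oxidation level.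

Key step: step 6

Remark: the double-bond geometry of 5 and 6 is not controlled and does not matter, because both alkenes of 6 end in the aromatic ring; the isomers drawn are representative, and 2, 15 and 17 are treated as purchasable.

## Route

Step 1
Reactants: 1 methyl acetoacetate; 2 (chloromethoxy)triisopropylsilane
Product: 4 methyl 3-oxo-5-(triisopropylsilyloxy)pentanoate, via dilithium dianion of methyl acetoacetate 3 (not isolated)
Conditions: LiN(iPr)2 (LDA, 2.1 equiv), THF, 0 °C; then 2, −78 → −20 °C; aq. NH4Cl
Reagents that add atoms: none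
Why: γ-Alkylation of an acetoacetate dianion with a chloromethyl ether; the terminal carbanion of 3 is its most nucleophilic site and reacts with the reactive α-chloro ether, while the bulky silyl group keeps the nucleophile away from silicon.

Step 2
Reactants: 4 methyl 3-oxo-5-(triisopropylsilyloxy)pentanoate
Product: 5 methyl (Z)-5-(triisopropylsilyloxy)-3-(trimethylsilyloxy)pent-2-enoate
Conditions: Me3SiCl, Et3N, toluene, 20 °C
Reagents that add atoms: chlorotrimethylsilane, C[Si](C)(C)Cl
Why: O-Silylation of the enolisable β-keto ester is the standard first stage in the preparation of 1,3-bis(silyloxy)dienes; the mild amine base leaves the β-silyloxy group in place.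

Step 3
Reactants: 5 methyl (Z)-5-(triisopropylsilyloxy)-3-(trimethylsilyloxy)pent-2-enoate
Product: 6 (1E,3E)-1-methoxy-5-(triisopropylsilyloxy)-1,3-bis(trimethylsilyloxy)penta-1,3-diene
Conditions: LiN(iPr)2 (LDA), Me3SiCl (present from the start), THF, −78 → 20 °C; hexane, filtration under argon, used crude
Reagents that add atoms: chlorotrimethylsilane, C[Si](C)(C)Cl
Why: γ-Deprotonation of the β-silyloxy enoate gives the extended ester dienolate, which is silylated on oxygen (second stage of the known bis(silyloxy)diene synthesis). Trapping in situ at −78 °C leaves the dienolate no time to expel the β-silyloxide.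

Step 4
Reactants: 7 4'-hydroxyacetophenone
Product: 8 1-[4-(triisopropylsilyloxy)phenyl]ethan-1-one
Conditions: iPr3SiCl, imidazole, DMF, 20 °C
Reagents that add atoms: chlorotriisopropylsilane, CC(C)[Si](Cl)(C(C)C)C(C)C
Why: Routine imidazole-promoted silylation of a phenol; the triisopropylsilyl ether is chosen because it is the aryl silyl ether most resistant to Lewis acid and base.

Step 5
Reactants: 8 1-[4-(triisopropylsilyloxy)phenyl]ethan-1-one; 9 trimethyl orthoformate
Product: 11 3,3-dimethoxy-1-[4-(triisopropylsilyloxy)phenyl]propan-1-one, via dimethoxycarbenium tetrafluoroborate 10 (not isolated)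
Conditions: 9, BF3·OEt2, CH2Cl2, −30 → 0 °C; then 8, iPr2NEt, −78 °C; aq. NaHCO3
Reagents that add atoms: none
Why: α-Formylation of a ketone at the acetal level: BF3·OEt2 turns the orthoformate into carbenium salt 10, and the enol form of 8, generated by the hindered amine in the Lewis-acidic medium, attacks it (Mukaiyama-type C–C bond formation). No alkoxide or aqueous acid is involved, so the aryl silyl ether is not at risk.

Step 6
Reactants: 6 (1E,3E)-1-methoxy-5-(triisopropylsilyloxy)-1,3-bis(trimethylsilyloxy)penta-1,3-diene; 11 3,3-dimethoxy-1-[4-(triisopropylsilyloxy)phenyl]propan-1-one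
Product: 13 methyl 2-hydroxy-3-[(triisopropylsilyloxy)methyl]-6-[4-(triisopropylsilyloxy)phenyl]benzoate, via open-chain methoxy diketo ester 12 (not isolated)
Conditions: TiCl4 (1.1 equiv), CH2Cl2, −78 → 20 °C; aq. NaHCO3
Reagents that add atoms: none
Why: TiCl4 ionises the acetal of 11 to an oxocarbenium ion, which is attacked by the terminal carbon of diene 6 (the carbon carrying the silyloxymethyl group) in a Mukaiyama-type addition to give adduct 12; this forms the C4–C5 bond of ring A. The remaining silyl ketene acetal carbon then adds to the TiCl4-activated aryl ketone in a 6-(enolexo)-exo-trig aldol closure, which forms the C1–C2 bond, and loss of methanol and water aromatises the ring to the salicylate. The closest known reaction type is the TiCl4-mediated formal [3+3] cyclocondensation of 1,3-bis(silyloxy)-1,3-dienes with β-keto acetals and related 1,3-dielectrophiles, which is also known for dienes substituted at the terminal carbon. No stereocentre is created, and the two stereocentres of 12 disappear on aromatisation. The step needs regioselectivity (aryl next to the ester, not next to the side chain); this follows from the order of events, because the oxocarbenium ion is far more electrophilic than the aryl ketone, which is further deactivated by its para silyloxy donor, and because the diene terminus is its most nucleophilic carbon. The step also needs both silyl ethers to survive: triisopropylsilyl ethers are poor Lewis bases, the aryl ether oxygen is conjugated to the ketone, and the mixture is kept cold and quenched with NaHCO3.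

Step 7
Reactants: 13 methyl 2-hydroxy-3-[(triisopropylsilyloxy)methyl]-6-[4-(triisopropylsilyloxy)phenyl]benzoate
Product: 14 methyl 3-[(triisopropylsilyloxy)methyl]-6-[4-(triisopropylsilyloxy)phenyl]-2-{[(trifluoromethyl)sulfonyl]oxy}benzoate
Conditions: Tf2O, pyridine, CH2Cl2, −78 → 0 °C
Reagents that add atoms: trifluoromethanesulfonic anhydride, O=S(=O)(OS(=O)(=O)C(F)(F)F)C(F)(F)F
Why: Triflation of a salicylate phenol with Tf2O and pyridine is routine even for hydrogen-bonded, flanked phenols; the pyridine buffer keeps the medium non-acidic, so the silyl ethers are untouched.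

Step 8
Reactants: 14 methyl 3-[(triisopropylsilyloxy)methyl]-6-[4-(triisopropylsilyloxy)phenyl]-2-{[(trifluoromethyl)sulfonyl]oxy}benzoate; 15 tert-butyl(4-ethynylphenoxy)dimethylsilane
Product: 16 methyl 2-{[4-(tert-butyldimethylsilyloxy)phenyl]ethynyl}-3-[(triisopropylsilyloxy)methyl]-6-[4-(triisopropylsilyloxy)phenyl]benzoate
Conditions: Pd(PPh3)2Cl2 (cat.), CuI (cat.), Et3N, DMF, 70 °C
Reagents that add atoms: none
Why: Sonogashira coupling of an aryl triflate; the ortho ester accelerates oxidative addition to zerovalent palladium, and the rod-shaped copper acetylide is the least hindered partner for a doubly flanked position. Triethylamine is too weak a base to cleave the aryl silyl ethers.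

Step 9
Reactants: 17 (4-bromophenoxy)(tert-butyl)dimethylsilane; 16 methyl 2-{[4-(tert-butyldimethylsilyloxy)phenyl]ethynyl}-3-[(triisopropylsilyloxy)methyl]-6-[4-(triisopropylsilyloxy)phenyl]benzoate
Product: 20 {2-{[4-(tert-butyldimethylsilyloxy)phenyl]ethynyl}-3-[(triisopropylsilyloxy)methyl]-6-[4-(triisopropylsilyloxy)phenyl]phenyl}bis[4-(tert-butyldimethylsilyloxy)phenyl]methanol, via [4-(tert-butyldimethylsilyloxy)phenyl]lithium 18 (not isolated), via diaryl ketone 19 (not isolated)
Conditions: 17 (3.0 equiv), n-BuLi (2.9 equiv), THF, −78 °C; then 16 (1.0 equiv), −78 → 0 °C; aq. NH4Cl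
Reagents that add atoms: (4-bromophenoxy)(tert-butyl)dimethylsilane (the second equivalent of 17, lithiated to 18 in the same flask), Brc1ccc(O[Si](C)(C)C(C)(C)C)cc1
Why: Bromine–lithium exchange turns 17 into aryllithium 18, and the ester consumes two equivalents of it (double addition of an organolithium to an ester): the first adduct collapses to the non-enolisable ketone 19, which is more electrophilic than the ester and takes the second equivalent. The linear alkyne on one flank leaves the carbonyl accessible, and staying at or below 0 °C keeps the tertiary lithium alkoxide from adding to the alkyne.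

Step 10
Reactants: 20 {2-{[4-(tert-butyldimethylsilyloxy)phenyl]ethynyl}-3-[(triisopropylsilyloxy)methyl]-6-[4-(triisopropylsilyloxy)phenyl]phenyl}bis[4-(tert-butyldimethylsilyloxy)phenyl]methanol
Product: 22 selaginellin, via pentahydroxy carbinol 21 (not isolated)
Conditions: Bu4NF, AcOH, THF, 0 → 20 °C; then 1 M aq. HCl, 20 °C
Reagents that add atoms: none
Why: Fluoride cleaves all four O–Si bonds, and the acetic acid buffer ensures that no free alkoxide or phenoxide sits next to the alkyne. Brief mild acid then ionises the doubly 4-hydroxyphenyl-substituted carbinol 21, and loss of a phenolic proton gives the quinone methide (dehydration of a 4-hydroxytrityl alcohol). The acid is too weak for Friedel–Crafts closure onto the C2 aryl ring.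

## Compound list

1 | methyl acetoacetate | COC(=O)CC(C)=O | starting material
2 | (chloromethoxy)triisopropylsilane | ClCO[Si](C(C)C)(C(C)C)C(C)C | starting material
3 | dilithium 1-methoxybuta-1,3-diene-1,3-diolate (dianion of methyl acetoacetate) | [Li+].[Li+].COC([O-])=CC([O-])=C | intermediate
4 | methyl 3-oxo-5-(triisopropylsilyloxy)pentanoate | COC(=O)CC(=O)CCO[Si](C(C)C)(C(C)C)C(C)C | intermediate
5 | methyl (Z)-5-(triisopropylsilyloxy)-3-(trimethylsilyloxy)pent-2-enoate | COC(=O)/C=C(/CCO[Si](C(C)C)(C(C)C)C(C)C)O[Si](C)(C)C | intermediate
6 | (1E,3E)-1-methoxy-5-(triisopropylsilyloxy)-1,3-bis(trimethylsilyloxy)penta-1,3-diene | CO/C(O[Si](C)(C)C)=C\C(O[Si](C)(C)C)=C/CO[Si](C(C)C)(C(C)C)C(C)C | intermediate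
7 | 4'-hydroxyacetophenone | CC(=O)c1ccc(O)cc1 | starting material
8 | 1-[4-(triisopropylsilyloxy)phenyl]ethan-1-one | CC(=O)c1ccc(O[Si](C(C)C)(C(C)C)C(C)C)cc1 | intermediate
9 | trimethyl orthoformate | COC(OC)OC | starting material
10 | dimethoxycarbenium tetrafluoroborate | CO[CH+]OC.F[B-](F)(F)F | intermediate
11 | 3,3-dimethoxy-1-[4-(triisopropylsilyloxy)phenyl]propan-1-one | COC(OC)CC(=O)c1ccc(O[Si](C(C)C)(C(C)C)C(C)C)cc1 | intermediate
12 | methyl 5-methoxy-3,7-dioxo-4-[(triisopropylsilyloxy)methyl]-7-[4-(triisopropylsilyloxy)phenyl]heptanoate (diastereomer mixture, present as its titanium enolate) | COC(=O)CC(=O)C(CO[Si](C(C)C)(C(C)C)C(C)C)C(OC)CC(=O)c1ccc(O[Si](C(C)C)(C(C)C)C(C)C)cc1 | intermediate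
13 | methyl 2-hydroxy-3-[(triisopropylsilyloxy)methyl]-6-[4-(triisopropylsilyloxy)phenyl]benzoate | COC(=O)c1c(O)c(CO[Si](C(C)C)(C(C)C)C(C)C)ccc1-c1ccc(O[Si](C(C)C)(C(C)C)C(C)C)cc1 | intermediate
14 | methyl 3-[(triisopropylsilyloxy)methyl]-6-[4-(triisopropylsilyloxy)phenyl]-2-{[(trifluoromethyl)sulfonyl]oxy}benzoate | COC(=O)c1c(OS(=O)(=O)C(F)(F)F)c(CO[Si](C(C)C)(C(C)C)C(C)C)ccc1-c1ccc(O[Si](C(C)C)(C(C)C)C(C)C)cc1 | intermediate
15 | tert-butyl(4-ethynylphenoxy)dimethylsilane | C#Cc1ccc(O[Si](C)(C)C(C)(C)C)cc1 | starting material
16 | methyl 2-{[4-(tert-butyldimethylsilyloxy)phenyl]ethynyl}-3-[(triisopropylsilyloxy)methyl]-6-[4-(triisopropylsilyloxy)phenyl]benzoate | COC(=O)c1c(C#Cc2ccc(O[Si](C)(C)C(C)(C)C)cc2)c(CO[Si](C(C)C)(C(C)C)C(C)C)ccc1-c1ccc(O[Si](C(C)C)(C(C)C)C(C)C)cc1 | intermediate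
17 | (4-bromophenoxy)(tert-butyl)dimethylsilane | Brc1ccc(O[Si](C)(C)C(C)(C)C)cc1 | starting material
18 | [4-(tert-butyldimethylsilyloxy)phenyl]lithium | [Li]c1ccc(O[Si](C)(C)C(C)(C)C)cc1 | intermediate
19 | [4-(tert-butyldimethylsilyloxy)phenyl]{2-{[4-(tert-butyldimethylsilyloxy)phenyl]ethynyl}-3-[(triisopropylsilyloxy)methyl]-6-[4-(triisopropylsilyloxy)phenyl]phenyl}methanone | O=C(c1ccc(O[Si](C)(C)C(C)(C)C)cc1)c1c(C#Cc2ccc(O[Si](C)(C)C(C)(C)C)cc2)c(CO[Si](C(C)C)(C(C)C)C(C)C)ccc1-c1ccc(O[Si](C(C)C)(C(C)C)C(C)C)cc1 | intermediate
20 | {2-{[4-(tert-butyldimethylsilyloxy)phenyl]ethynyl}-3-[(triisopropylsilyloxy)methyl]-6-[4-(triisopropylsilyloxy)phenyl]phenyl}bis[4-(tert-butyldimethylsilyloxy)phenyl]methanol | OC(c1ccc(O[Si](C)(C)C(C)(C)C)cc1)(c1ccc(O[Si](C)(C)C(C)(C)C)cc1)c1c(C#Cc2ccc(O[Si](C)(C)C(C)(C)C)cc2)c(CO[Si](C(C)C)(C(C)C)C(C)C)ccc1-c1ccc(O[Si](C(C)C)(C(C)C)C(C)C)cc1 | intermediate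
21 | {3-(hydroxymethyl)-6-(4-hydroxyphenyl)-2-[(4-hydroxyphenyl)ethynyl]phenyl}bis(4-hydroxyphenyl)methanol | OC(c1ccc(O)cc1)(c1ccc(O)cc1)c1c(C#Cc2ccc(O)cc2)c(CO)ccc1-c1ccc(O)cc1 | intermediate
22 | selaginellin, 4-{[3-(hydroxymethyl)-6-(4-hydroxyphenyl)-2-[(4-hydroxyphenyl)ethynyl]phenyl](4-hydroxyphenyl)methylidene}cyclohexa-2,5-dien-1-one | O=C1C=CC(=C(c2ccc(O)cc2)c2c(-c3ccc(O)cc3)ccc(CO)c2C#Cc2ccc(O)cc2)C=C1 | target

## Step count and least certain steps

Total step count: 10. Longest linear sequence: 8 steps (steps 1, 2, 3, 6, 7, 8, 9, 10); the keto acetal branch (steps 4 and 5) joins at step 6.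

**Step 6 (key step).** The main risk is loss of the oxygenated arm. The β-silyloxy ketone stage of 12 can eliminate silyloxide, and the benzylic silyl ether next to the titanium phenoxide can ionise along an ortho-quinone methide pathway. A further risk is that the substituted diene terminus reacts so slowly that diene hydrolysis or attack at the ketone (reversed regiochemistry) competes. The fallback keeps the same ring closure but adds the arm afterwards. It sets out from 1 and 11 and returns at 13.
- Compound 1 is silylated as in step 2 to methyl (Z)-3-(trimethylsilyloxy)but-2-enoate F1, and as in step 3 to 1-methoxy-1,3-bis(trimethylsilyloxy)buta-1,3-diene F2.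
- TiCl4-mediated annulation of F2 with 11 should give methyl 2-hydroxy-6-[4-(triisopropylsilyloxy)phenyl]benzoate F3.
- Magnesium phenoxide-directed ortho-formylation (MgCl2, Et3N, paraformaldehyde, MeCN, reflux) at the only free ortho position gives methyl 3-formyl-2-hydroxy-6-[4-(triisopropylsilyloxy)phenyl]benzoate F4.
- NaBH4 in MeOH gives methyl 2-hydroxy-3-(hydroxymethyl)-6-[4-(triisopropylsilyloxy)phenyl]benzoate F5.
- iPr3SiCl and imidazole silylate the primary alcohol in preference to the hydrogen-bonded phenol and give 13.

**Step 8.** Oxidative addition into the doubly flanked C–O bond may be slow. Copper-mediated oxidative dimerisation of 15 and S–O cleavage of the triflate back to the phenol would then compete. The fallback replaces the copper acetylide by a preformed alkynyl metal and needs neither amine nor copper. It sets out from 15 and 14 and returns at 16. Compound 15 is stannylated with Bu3SnOMe (neat, 60 °C, methanol removed) to tributyl{[4-(tert-butyldimethylsilyloxy)phenyl]ethynyl}stannane F6. Stille coupling of F6 with 14 (Pd(PPh3)4, LiCl, 1,4-dioxane, 90 °C) gives 16.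

**Step 9.** The addition may stall at the ester or at ketone 19 because of crowding. Forcing it by warming invites addition of the tertiary lithium alkoxide across the neighbouring alkyne or attack of the aryllithium at silicon. The fallback separates the two additions and starts from a far less hindered aldehyde. It sets out from 16 and returns at 19 and then 20.
- iBu2AlH (CH2Cl2, −78 → 0 °C) reduces 16 to {2-{[4-(tert-butyldimethylsilyloxy)phenyl]ethynyl}-3-[(triisopropylsilyloxy)methyl]-6-[4-(triisopropylsilyloxy)phenyl]phenyl}methanol F7.
- Dess–Martin oxidation gives 2-{[4-(tert-butyldimethylsilyloxy)phenyl]ethynyl}-3-[(triisopropylsilyloxy)methyl]-6-[4-(triisopropylsilyloxy)phenyl]benzaldehyde F8.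
- One equivalent of 18 at −78 °C gives racemic [4-(tert-butyldimethylsilyloxy)phenyl]{2-{[4-(tert-butyldimethylsilyloxy)phenyl]ethynyl}-3-[(triisopropylsilyloxy)methyl]-6-[4-(triisopropylsilyloxy)phenyl]phenyl}methanol F9.
- A second Dess–Martin oxidation gives ketone 19, now isolated.
- Aryllithium 18 premixed with CeCl3 (THF, −78 °C) adds to 19 and gives 20.

**Step 10.** The primary triisopropylsilyl ether cleaves slowly under buffered fluoride. Pushing with unbuffered fluoride would expose the alkyne to a benzylic alkoxide or a phenoxide and lead to cyclisation. Pushing the ionisation with stronger acid would lead to fluorene closure. The fallback exchanges the slow group for a triethylsilyl ether at a robust stage. It sets out from 14 and returns at 22.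
- Dilute HCl in THF and MeOH cleaves only the alkyl silyl ether of 14, since aryl silyl ethers are the acid-stable ones, and gives methyl 3-(hydroxymethyl)-6-[4-(triisopropylsilyloxy)phenyl]-2-{[(trifluoromethyl)sulfonyl]oxy}benzoate F10.
- Et3SiCl and imidazole give methyl 3-[(triethylsilyloxy)methyl]-6-[4-(triisopropylsilyloxy)phenyl]-2-{[(trifluoromethyl)sulfonyl]oxy}benzoate F11.
- Sonogashira coupling with 15 as in step 8 gives methyl 2-{[4-(tert-butyldimethylsilyloxy)phenyl]ethynyl}-3-[(triethylsilyloxy)methyl]-6-[4-(triisopropylsilyloxy)phenyl]benzoate F12.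
- Double addition of 18 (two equivalents, from 17) as in step 9 passes through [4-(tert-butyldimethylsilyloxy)phenyl]{2-{[4-(tert-butyldimethylsilyloxy)phenyl]ethynyl}-3-[(triethylsilyloxy)methyl]-6-[4-(triisopropylsilyloxy)phenyl]phenyl}methanone F13 and gives {2-{[4-(tert-butyldimethylsilyloxy)phenyl]ethynyl}-3-[(triethylsilyloxy)methyl]-6-[4-(triisopropylsilyloxy)phenyl]phenyl}bis[4-(tert-butyldimethylsilyloxy)phenyl]methanol F14.
- In F14 all four silyl ethers fall quickly to buffered Bu4NF at 0 °C, and mild acid then gives 22 through 21.

**Step 1.** The hard chloromethyl ether may alkylate on oxygen or a second time at carbon. The fallback is an aldol in place of the alkylation. It sets out from 1 through dianion 3 and returns at 4. Monomeric formaldehyde (from cracked paraformaldehyde) is passed into 3 at −78 °C to give methyl 5-hydroxy-3-oxopentanoate F15. This is silylated at once with iPr3SiOTf and 2,6-lutidine (CH2Cl2, −78 °C), before it can dehydrate, to give 4.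

## Further compounds

F1 | step 6 | methyl (Z)-3-(trimethylsilyloxy)but-2-enoate | COC(=O)/C=C(/C)O[Si](C)(C)C
F2 | step 6 | 1-methoxy-1,3-bis(trimethylsilyloxy)buta-1,3-diene (either geometry) | COC(O[Si](C)(C)C)=CC(=C)O[Si](C)(C)C
F3 | step 6 | methyl 2-hydroxy-6-[4-(triisopropylsilyloxy)phenyl]benzoate | COC(=O)c1c(O)cccc1-c1ccc(O[Si](C(C)C)(C(C)C)C(C)C)cc1
F4 | step 6 | methyl 3-formyl-2-hydroxy-6-[4-(triisopropylsilyloxy)phenyl]benzoate | COC(=O)c1c(O)c(C=O)ccc1-c1ccc(O[Si](C(C)C)(C(C)C)C(C)C)cc1
F5 | step 6 | methyl 2-hydroxy-3-(hydroxymethyl)-6-[4-(triisopropylsilyloxy)phenyl]benzoate | COC(=O)c1c(O)c(CO)ccc1-c1ccc(O[Si](C(C)C)(C(C)C)C(C)C)cc1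
F6 | step 8 | tributyl{[4-(tert-butyldimethylsilyloxy)phenyl]ethynyl}stannane | CCCC[Sn](CCCC)(CCCC)C#Cc1ccc(O[Si](C)(C)C(C)(C)C)cc1
F7 | step 9 | {2-{[4-(tert-butyldimethylsilyloxy)phenyl]ethynyl}-3-[(triisopropylsilyloxy)methyl]-6-[4-(triisopropylsilyloxy)phenyl]phenyl}methanol | OCc1c(C#Cc2ccc(O[Si](C)(C)C(C)(C)C)cc2)c(CO[Si](C(C)C)(C(C)C)C(C)C)ccc1-c1ccc(O[Si](C(C)C)(C(C)C)C(C)C)cc1
F8 | step 9 | 2-{[4-(tert-butyldimethylsilyloxy)phenyl]ethynyl}-3-[(triisopropylsilyloxy)methyl]-6-[4-(triisopropylsilyloxy)phenyl]benzaldehyde | O=Cc1c(C#Cc2ccc(O[Si](C)(C)C(C)(C)C)cc2)c(CO[Si](C(C)C)(C(C)C)C(C)C)ccc1-c1ccc(O[Si](C(C)C)(C(C)C)C(C)C)cc1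
F9 | step 9 | [4-(tert-butyldimethylsilyloxy)phenyl]{2-{[4-(tert-butyldimethylsilyloxy)phenyl]ethynyl}-3-[(triisopropylsilyloxy)methyl]-6-[4-(triisopropylsilyloxy)phenyl]phenyl}methanol (racemic) | OC(c1ccc(O[Si](C)(C)C(C)(C)C)cc1)c1c(C#Cc2ccc(O[Si](C)(C)C(C)(C)C)cc2)c(CO[Si](C(C)C)(C(C)C)C(C)C)ccc1-c1ccc(O[Si](C(C)C)(C(C)C)C(C)C)cc1
F10 | step 10 | methyl 3-(hydroxymethyl)-6-[4-(triisopropylsilyloxy)phenyl]-2-{[(trifluoromethyl)sulfonyl]oxy}benzoate | COC(=O)c1c(OS(=O)(=O)C(F)(F)F)c(CO)ccc1-c1ccc(O[Si](C(C)C)(C(C)C)C(C)C)cc1
F11 | step 10 | methyl 3-[(triethylsilyloxy)methyl]-6-[4-(triisopropylsilyloxy)phenyl]-2-{[(trifluoromethyl)sulfonyl]oxy}benzoate | COC(=O)c1c(OS(=O)(=O)C(F)(F)F)c(CO[Si](CC)(CC)CC)ccc1-c1ccc(O[Si](C(C)C)(C(C)C)C(C)C)cc1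
F12 | step 10 | methyl 2-{[4-(tert-butyldimethylsilyloxy)phenyl]ethynyl}-3-[(triethylsilyloxy)methyl]-6-[4-(triisopropylsilyloxy)phenyl]benzoate | COC(=O)c1c(C#Cc2ccc(O[Si](C)(C)C(C)(C)C)cc2)c(CO[Si](CC)(CC)CC)ccc1-c1ccc(O[Si](C(C)C)(C(C)C)C(C)C)cc1
F13 | step 10 | [4-(tert-butyldimethylsilyloxy)phenyl]{2-{[4-(tert-butyldimethylsilyloxy)phenyl]ethynyl}-3-[(triethylsilyloxy)methyl]-6-[4-(triisopropylsilyloxy)phenyl]phenyl}methanone | O=C(c1ccc(O[Si](C)(C)C(C)(C)C)cc1)c1c(C#Cc2ccc(O[Si](C)(C)C(C)(C)C)cc2)c(CO[Si](CC)(CC)CC)ccc1-c1ccc(O[Si](C(C)C)(C(C)C)C(C)C)cc1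
F14 | step 10 | {2-{[4-(tert-butyldimethylsilyloxy)phenyl]ethynyl}-3-[(triethylsilyloxy)methyl]-6-[4-(triisopropylsilyloxy)phenyl]phenyl}bis[4-(tert-butyldimethylsilyloxy)phenyl]methanol | OC(c1ccc(O[Si](C)(C)C(C)(C)C)cc1)(c1ccc(O[Si](C)(C)C(C)(C)C)cc1)c1c(C#Cc2ccc(O[Si](C)(C)C(C)(C)C)cc2)c(CO[Si](CC)(CC)CC)ccc1-c1ccc(O[Si](C(C)C)(C(C)C)C(C)C)cc1
F15 | step 1 | methyl 5-hydroxy-3-oxopentanoate | COC(=O)CC(=O)CCO
A1 | alternative 1 | {6-[(tert-butyldimethylsilyloxy)methyl]-2-[methoxybis(4-methoxyphenyl)methyl]-3-(4-methoxyphenyl)phenyl}(4-methoxyphenyl)methanone | COc1ccc(cc1)C(=O)c1c(CO[Si](C)(C)C(C)(C)C)ccc(-c2ccc(OC)cc2)c1C(OC)(c1ccc(OC)cc1)c1ccc(OC)cc1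
A2 | alternative 1 | lithio(trimethylsilyl)diazomethane | [Li]C(=[N+]=[N-])[Si](C)(C)C
A3 | alternative 1 | tert-butyl{[3-[methoxybis(4-methoxyphenyl)methyl]-4-(4-methoxyphenyl)-2-[(4-methoxyphenyl)ethynyl]phenyl]methoxy}dimethylsilane | COc1ccc(cc1)C#Cc1c(CO[Si](C)(C)C(C)(C)C)ccc(-c2ccc(OC)cc2)c1C(OC)(c1ccc(OC)cc1)c1ccc(OC)cc1
A4 | alternative 2 | 1,1,3-tris(4-methoxyphenyl)prop-2-yn-1-yl 4-(tert-butyldimethylsilyloxy)but-2-ynoate | COc1ccc(cc1)C#CC(OC(=O)C#CCO[Si](C)(C)C(C)(C)C)(c1ccc(OC)cc1)c1ccc(OC)cc1
A5 | alternative 2 | acetylene | C#C
A6 | alternative 2 | chlorotris(triphenylphosphine)rhodium, RhCl(PPh3)3 | Cl[Rh](P(c1ccccc1)(c1ccccc1)c1ccccc1)(P(c1ccccc1)(c1ccccc1)c1ccccc1)P(c1ccccc1)(c1ccccc1)c1ccccc1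
A7 | alternative 2 | 3,3,4-tris(4-methoxyphenyl)-7-[(tert-butyldimethylsilyloxy)methyl]isobenzofuran-1(3H)-one | O=C1OC(c2ccc(OC)cc2)(c2ccc(OC)cc2)c2c(-c3ccc(OC)cc3)ccc(CO[Si](C)(C)C(C)(C)C)c12
A8 | alternative 3 | methyl 6-[(4-methoxyphenyl)ethynyl]-2-oxo-2H-pyran-5-carboxylate | COC(=O)C1=C(C#Cc2ccc(OC)cc2)OC(=O)C=C1
A9 | alternative 3 | 4,4',4''-(prop-1-yne-1,3,3-triyl)tris(methoxybenzene) | COc1ccc(cc1)C#CC(c1ccc(OC)cc1)c1ccc(OC)cc1
A10 | alternative 3 | methyl 3-[bis(4-methoxyphenyl)methyl]-4-(4-methoxyphenyl)-2-[(4-methoxyphenyl)ethynyl]benzoate | COC(=O)c1ccc(-c2ccc(OC)cc2)c(C(c2ccc(OC)cc2)c2ccc(OC)cc2)c1C#Cc1ccc(OC)cc1
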